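## Retrosynthetic overview

- The target is an unsymmetrical trimer with no stereocentre. Central ring B is 2,4,6-trihydroxyacetophenone. Outer ring A is an aspidinol unit (OMe para to the butanoyl, CH2 next to the OMe). Outer ring C is its O-methyl regioisomer (OMe ortho to the butanoyl, CH2 between two OH groups).
- Both ArCH2–Ar bonds are cut. Each CH2 comes from a Mannich base of an outer ring, which reacts through its ortho-quinone methide with ring B. The A–B bond is made first (excess B), then the B–C bond.
- Both outer rings come from one ketone, 2. Para-O-methylation gives ring A. 4,6-Di-O-benzylation, 2-O-methylation and hydrogenolysis give ring C.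
- No ring is built. The three benzene rings are bought (1 used twice, and 5) and joined in the order A–B, then C.

Assumption: the SMILES holds no stereocentre, so the compound is made as the one achiral species drawn, and the two outer rings are read exactly as written (regioisomers, not identical).

## Route

Step 1
Reactants: 1 2-methylbenzene-1,3,5-triol (2,4,6-trihydroxytoluene)
Product: 2 1-(2,4,6-trihydroxy-3-methylphenyl)butan-1-one
Conditions: butanoyl chloride (1.05 equiv), AlCl3 (3.5 equiv), PhNO2/CH2Cl2, 0 to 45 °C; ice/2 M HCl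
Reagents that add atoms: butanoyl chloride, CCCC(Cl)=O
Why: Friedel–Crafts acylation of a highly activated ring whose two free carbons are equivalent, so one ketone forms and the new acyl group deactivates the ring against a second acylation.

Step 2 (uses about 40% of 2)
Reactants: 2 1-(2,4,6-trihydroxy-3-methylphenyl)butan-1-one
Product: 3 1-(2,6-dihydroxy-4-methoxy-3-methylphenyl)butan-1-one (aspidinol)
Conditions: Me2SO4 (1.0 equiv), K2CO3 (1.1 equiv), acetone, 20 to 40 °C; chromatography
Reagents that add atoms: dimethyl sulfate, COS(=O)(=O)OC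
Why: Williamson-type O-methylation with limiting reagent goes first to the 4-OH, which is para to the ketone, the most acidic, and the only OH not hydrogen-bonded to the carbonyl.

Step 3
Reactants: 3 1-(2,6-dihydroxy-4-methoxy-3-methylphenyl)butan-1-one
Product: 4 1-{3-[(dimethylamino)methyl]-2,6-dihydroxy-4-methoxy-5-methylphenyl}butan-1-one
Conditions: 37% aq. HCHO (1.1 equiv) premixed with 40% aq. Me2NH (1.5 equiv), EtOH, 0 °C to rt; filter the precipitated zwitterion
Reagents that add atoms: formaldehyde, C=O; dimethylamine, CNC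
Why: Mannich aminomethylation at the only unsubstituted ring carbon, so the position is forced, and premixing amine and formaldehyde suppresses methylene-bis(aspidinol).

Step 4
Reactants: 4 1-{3-[(dimethylamino)methyl]-2,6-dihydroxy-4-methoxy-5-methylphenyl}butan-1-one; 5 1-(2,4,6-trihydroxyphenyl)ethan-1-one (dried, 3 equiv)
Product: 7 1-{3-[(3-butanoyl-2,4-dihydroxy-6-methoxy-5-methylphenyl)methyl]-2,4,6-trihydroxyphenyl}ethan-1-one, via ring-A ortho-quinone methide 6 (not isolated)
Conditions: 1,4-dioxane, 95 °C, N2 sparge, 3 h; dilute HCl wash; chromatography (excess 5 recovered)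
Reagents that add atoms: none
Why: Thermal retro-Michael loss of dimethylamine gives ortho-quinone methide 6, which is trapped by Michael-type (Friedel–Crafts-like) C-alkylation at one of the two equivalent free carbons of 5, and the threefold excess of 5 holds the reaction at the mono-adduct.

Step 5 (uses about 60% of 2)
Reactants: 2 1-(2,4,6-trihydroxy-3-methylphenyl)butan-1-one
Product: 9 1-[4,6-bis(benzyloxy)-2-hydroxy-3-methylphenyl]butan-1-one, via 4-O-benzyl ether 8 (not isolated)
Conditions: BnBr (2.1 equiv), K2CO3 (2.5 equiv), acetone, reflux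
Reagents that add atoms: benzyl bromide, BrCc1ccccc1
Why: Williamson ether synthesis takes the para 4-OH first and then the less hindered ortho 6-OH, leaving the 2-OH, which is wedged between the ketone and the C-methyl group and hydrogen-bonded to the carbonyl.

Step 6
Reactants: 9 1-[4,6-bis(benzyloxy)-2-hydroxy-3-methylphenyl]butan-1-one
Product: 10 1-[4,6-bis(benzyloxy)-2-methoxy-3-methylphenyl]butan-1-one
Conditions: MeI (3 equiv), K2CO3 (3 equiv), DMF, 50 °C
Reagents that add atoms: iodomethane, CI
Why: Williamson O-methylation of the last, chelated phenol under forcing conditions, with the benzyl ethers and the ketone inert to K2CO3/MeI.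

Step 7
Reactants: 10 1-[4,6-bis(benzyloxy)-2-methoxy-3-methylphenyl]butan-1-one
Product: 13 1-(4,6-dihydroxy-2-methoxy-3-methylphenyl)butan-1-one, via 4-O-benzyl 6-hydroxy ketone 11 (not isolated), via 6-O-benzyl 4-hydroxy ketone 12 (not isolated)
Conditions: H2 (1 atm), 10% Pd/C, EtOAc/MeOH, rt; stop after 2 equiv H2
Reagents that add atoms: none
Why: Catalytic hydrogenolysis removes both benzyl ethers, while the aryl ketone and the methyl ether survive neutral conditions at 1 atm.

Step 8
Reactants: 13 1-(4,6-dihydroxy-2-methoxy-3-methylphenyl)butan-1-one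
Product: 14 1-{3-[(dimethylamino)methyl]-2,4-dihydroxy-6-methoxy-5-methylphenyl}butan-1-one
Conditions: 37% aq. HCHO (1.1 equiv) premixed with 40% aq. Me2NH (1.5 equiv), EtOH, 0 °C; filter the precipitate
Reagents that add atoms: formaldehyde, C=O; dimethylamine, CNC
Why: Mannich reaction at the only free ring carbon, which lies between two OH groups and is strongly nucleophilic.

Step 9
Reactants: 7 1-{3-[(3-butanoyl-2,4-dihydroxy-6-methoxy-5-methylphenyl)methyl]-2,4,6-trihydroxyphenyl}ethan-1-one; 14 1-{3-[(dimethylamino)methyl]-2,4-dihydroxy-6-methoxy-5-methylphenyl}butan-1-one (1.15 equiv)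
Product: 16 1-{3-[(3-butanoyl-2,4-dihydroxy-6-methoxy-5-methylphenyl)methyl]-5-[(3-butanoyl-2,6-dihydroxy-4-methoxy-5-methylphenyl)methyl]-2,4,6-trihydroxyphenyl}ethan-1-one, via ring-C ortho-quinone methide 15 (not isolated)
Conditions: 1,4-dioxane, 95 °C, N2 sparge; dilute HCl wash; chromatography, then crystallisation
Reagents that add atoms: none
Why: The same ortho-quinone methide Michael-type C-alkylation, now at the single remaining nucleophilic carbon of ring B in 7, fixes the A–B–C order, and no stereocentre is created anywhere in the route.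

## Compound list

1 | 2-methylbenzene-1,3,5-triol | Cc1c(O)cc(O)cc1O | starting material
2 | 1-(2,4,6-trihydroxy-3-methylphenyl)butan-1-one | CCCC(=O)c1c(O)cc(O)c(C)c1O | intermediate
3 | 1-(2,6-dihydroxy-4-methoxy-3-methylphenyl)butan-1-one (aspidinol) | CCCC(=O)c1c(O)cc(OC)c(C)c1O | intermediate
4 | 1-{3-[(dimethylamino)methyl]-2,6-dihydroxy-4-methoxy-5-methylphenyl}butan-1-one | CCCC(=O)c1c(O)c(CN(C)C)c(OC)c(C)c1O | intermediate
5 | 1-(2,4,6-trihydroxyphenyl)ethan-1-one | CC(=O)c1c(O)cc(O)cc1O | starting material
6 | 2-butanoyl-3-hydroxy-5-methoxy-4-methyl-6-methylidenecyclohexa-2,4-dien-1-one (ring-A ortho-quinone methide, formed in the flask) | CCCC(=O)C1=C(O)C(C)=C(OC)C(=C)C1=O | intermediate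
7 | 1-{3-[(3-butanoyl-2,4-dihydroxy-6-methoxy-5-methylphenyl)methyl]-2,4,6-trihydroxyphenyl}ethan-1-one | CCCC(=O)c1c(O)c(C)c(OC)c(Cc2c(O)cc(O)c(C(C)=O)c2O)c1O | intermediate
8 | 1-[4-(benzyloxy)-2,6-dihydroxy-3-methylphenyl]butan-1-one (formed in the flask) | CCCC(=O)c1c(O)cc(OCc2ccccc2)c(C)c1O | intermediate
9 | 1-[4,6-bis(benzyloxy)-2-hydroxy-3-methylphenyl]butan-1-one | CCCC(=O)c1c(O)c(C)c(OCc2ccccc2)cc1OCc1ccccc1 | intermediate
10 | 1-[4,6-bis(benzyloxy)-2-methoxy-3-methylphenyl]butan-1-one | CCCC(=O)c1c(OC)c(C)c(OCc2ccccc2)cc1OCc1ccccc1 | intermediate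
11 | 1-[4-(benzyloxy)-6-hydroxy-2-methoxy-3-methylphenyl]butan-1-one (formed in the flask) | CCCC(=O)c1c(OC)c(C)c(OCc2ccccc2)cc1O | intermediate
12 | 1-[6-(benzyloxy)-4-hydroxy-2-methoxy-3-methylphenyl]butan-1-one (formed in the flask) | CCCC(=O)c1c(OC)c(C)c(O)cc1OCc1ccccc1 | intermediate
13 | 1-(4,6-dihydroxy-2-methoxy-3-methylphenyl)butan-1-one | CCCC(=O)c1c(OC)c(C)c(O)cc1O | intermediate
14 | 1-{3-[(dimethylamino)methyl]-2,4-dihydroxy-6-methoxy-5-methylphenyl}butan-1-one | CCCC(=O)c1c(OC)c(C)c(O)c(CN(C)C)c1O | intermediate
15 | 4-butanoyl-5-hydroxy-3-methoxy-2-methyl-6-methylidenecyclohexa-2,4-dien-1-one (ring-C ortho-quinone methide, formed in the flask) | CCCC(=O)C1=C(O)C(=C)C(=O)C(C)=C1OC | intermediate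
16 | 1-{3-[(3-butanoyl-2,4-dihydroxy-6-methoxy-5-methylphenyl)methyl]-5-[(3-butanoyl-2,6-dihydroxy-4-methoxy-5-methylphenyl)methyl]-2,4,6-trihydroxyphenyl}ethan-1-one | CCCC(=O)c1c(O)c(C)c(OC)c(Cc2c(O)c(Cc3c(O)c(C)c(OC)c(C(=O)CCC)c3O)c(O)c(C(C)=O)c2O)c1O | target

## Step count and risks

Total step count: 9.
Longest linear sequence: 6 (steps 1, 5, 6, 7, 8, 9). The ring-A branch (steps 1, 2, 3, 4, 9) is 5.

The three steps most likely to fail:

Step 9 (final hetero-coupling). Mannich base 14 carries its CH2NMe2 between two OH groups and may self-condense. The liberated amine may also scramble the diarylmethane links, giving A–B–A and C–B–C trimers. The fallback reverses the roles of the partners and sets out from 7. Compound 7 is aminomethylated at its last free ring-B carbon (aq. HCHO/Me2NH, EtOH, 0 °C) to give 1-{3-[(3-butanoyl-2,4-dihydroxy-6-methoxy-5-methylphenyl)methyl]-5-[(dimethylamino)methyl]-2,4,6-trihydroxyphenyl}ethan-1-one F1. F1 is heated in dioxane with the free phenol 13, used directly so that step 8 is dropped. The quinone methide is then generated on ring B and captured by the small, unhindered monomer. The fallback comes back to the route at 16.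

Step 4 (mono-alkylation of a nucleophile with two equivalent sites). Over-alkylation to the A–B–A trimer or base-induced scrambling may erode the yield. The fallback sets out from 3 and avoids both the amine and the quinone methide precursor. Vilsmeier–Haack formylation of 3 (POCl3, DMF, EtOAc, 0 °C to rt, aqueous hydrolysis) at its only free carbon gives 3-butanoyl-2,4-dihydroxy-6-methoxy-5-methylbenzaldehyde F2. F2 is then joined to 5 (3 equiv) by acid-mediated reductive Friedel–Crafts benzylation (Et3SiH, CF3CO2H, CH2Cl2, 0 °C). The protonated aldehyde is attacked by 5, the diaryl carbinol ionises, and the cation is reduced by the silane. The fallback comes back at 7.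

Step 5 (regioselective dibenzylation). Alkylation may give the 2,4-di-O-benzyl isomer or a mixture. The fallback sets out from 2 and replaces kinetic discrimination in the alkylation by selective dealkylation. Exhaustive benzylation (BnBr 4 equiv, K2CO3, DMF, 70 °C) gives 1-[2,4,6-tris(benzyloxy)-3-methylphenyl]butan-1-one F3, into which any isomer mixture also converges. One equivalent of BCl3 (CH2Cl2, −78 °C) is then chelated by the ketone and cleaves an ortho ether. Strain relief selects the benzyl ether flanked by both the acyl and the methyl group. The fallback comes back at 9.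

## Further compounds

F1 | step 9 | 1-{3-[(3-butanoyl-2,4-dihydroxy-6-methoxy-5-methylphenyl)methyl]-5-[(dimethylamino)methyl]-2,4,6-trihydroxyphenyl}ethan-1-one | CCCC(=O)c1c(O)c(C)c(OC)c(Cc2c(O)c(CN(C)C)c(O)c(C(C)=O)c2O)c1O
F2 | step 4 | 3-butanoyl-2,4-dihydroxy-6-methoxy-5-methylbenzaldehyde | CCCC(=O)c1c(O)c(C=O)c(OC)c(C)c1O
F3 | step 5 | 1-[2,4,6-tris(benzyloxy)-3-methylphenyl]butan-1-one | CCCC(=O)c1c(OCc2ccccc2)c(C)c(OCc2ccccc2)cc1OCc1ccccc1
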